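**Assumption:** recombinant type 2 (legume) chalcone isomerase (EC 5.5.1.6, Medicago sativa gene expressed in Escherichia coli) is treated as an available catalyst. Flavan numbering is used: ring A = benzo ring, ring B = 2-aryl, ring C = pyran (O1, C2, C3, C4), ring D = phloroglucinol ring. MOM = methoxymethyl, TBS = tert-butyldimethylsilyl, Bn = benzyl.

## Retrosynthetic overview

- The target is a 2,4-cis-4-arylflavan. Rings A, C and B carry oxygen at C7 and C4' and none at C5, which is the skeleton of (2S)-liquiritigenin; its C2 already has the target configuration and its C4 carbonyl carbon is where ring D (the lauroylphloroglucinol) is attached.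
- Late stage: the acyl–ring D bond by Friedel–Crafts lauroylation; C4–H by ionic hydrogenation of a tertiary benzylic carbinol (C2 controls C4); C4–ring D by addition of a 2,4,6-tris(benzyloxy)phenylcerium reagent to the silylated flavanone.
- Key disconnection: O1–C2 of ring C, closed by chalcone isomerase-catalysed oxa-Michael addition in isoliquiritigenin, which sets C2.
- Isoliquiritigenin comes from a Claisen–Schmidt condensation of MOM-protected 2',4'-dihydroxyacetophenone and 4-hydroxybenzaldehyde.
- Ring order: rings A, B and D are bought as benzene rings; ring C is the only ring formed.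

Key step: step 5

## Route

Step 1
Reactants: 1 2',4'-dihydroxyacetophenone
Product: 2 2'-hydroxy-4'-(methoxymethoxy)acetophenone
Conditions: MOMCl (1.1 equiv), K2CO3, acetone, 0 °C → rt
Reagents that add atoms: chloromethyl methyl ether, COCCl
Why: Williamson-type O-alkylation should occur only at the 4'-hydroxyl, because the 2'-hydroxyl is hydrogen-bonded to the acetyl carbonyl and is much less nucleophilic.

Step 2
Reactants: 3 4-hydroxybenzaldehyde
Product: 4 4-(methoxymethoxy)benzaldehyde
Conditions: MOMCl (1.2 equiv), K2CO3, DMF, 0 °C → rt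
Reagents that add atoms: chloromethyl methyl ether, COCCl
Why: Williamson O-alkylation of the phenoxide removes the only acidic proton of the aldehyde partner, so that it stays electrophilic under the strongly basic condensation conditions.

Step 3
Reactants: 2 2'-hydroxy-4'-(methoxymethoxy)acetophenone; 4 4-(methoxymethoxy)benzaldehyde
Product: 6 (E)-2'-hydroxy-4,4'-bis(methoxymethoxy)chalcone, via aldol adduct 5 (not isolated)
Conditions: KOH (aq. 50%, excess), EtOH, rt; then AcOH to pH 6 at 0 °C
Reagents that add atoms: none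
Why: Claisen–Schmidt (crossed aldol) condensation, in which the acetophenone enolate adds to the non-enolisable aldehyde and the aldol adduct loses water by E1cB elimination to the favoured E-enone; the MOM ethers are base-stable and the 2'-phenoxide keeps the product on the chalcone side.

Step 4
Reactants: 6 (E)-2'-hydroxy-4,4'-bis(methoxymethoxy)chalcone
Product: 7 isoliquiritigenin ((E)-2',4,4'-trihydroxychalcone)
Conditions: 3 M aq. HCl/MeOH (1:5), 60 °C, short reaction time; recrystallisation from aq. EtOH
Reagents that add atoms: none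
Why: Acid-catalysed acetal cleavage (transacetalisation of the MOM groups to methanol) frees both phenols, while acid-induced cyclisation of the hydrogen-bonded 2'-hydroxychalcone is slow, and the recrystallisation is planned to remove any racemic flavanone before the enzymatic step.

Step 5
Reactants: 7 isoliquiritigenin
Product: 8 (2S)-liquiritigenin ((2S)-7,4'-dihydroxyflavanone)
Conditions: recombinant type 2 chalcone isomerase (Medicago sativa, EC 5.5.1.6), 50 mM potassium phosphate buffer pH 7.0, 10% v/v DMSO, 25 °C, substrate fed in portions; then pH 5, EtOAc extraction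
Reagents that add atoms: none
Why: In the active site the 2'-hydroxyl is ionised and the phenoxide adds to the enone β-carbon (intramolecular oxa-Michael addition), the enolate being stabilised by the hydrogen-bond network of the enzyme and then protonated at C3. The closest known reaction type is the enzymatic chalcone-to-flavanone isomerisation of 6'-deoxychalcones by legume chalcone isomerases, for which isoliquiritigenin is a natural substrate. Ring C closes in a 6-endo-trig mode with formation of the O1–C2 bond. The single new stereocentre, C2, is set by the catalyst, whose active site presents only one enantioface of the β-carbon to the phenoxide and so gives the 2S configuration. Only enantiofacial selectivity is needed, since no other hydroxyl can reach the β-carbon, and the substrate supports it because the 2'-OH···O=C hydrogen bond and the missing 6'-hydroxyl make the uncatalysed racemic closure slow at neutral pH. The enzyme forms and reopens only the 2S flavanone, so equilibration through the enzyme should not erode the configuration; the enantiomeric purity would be checked by chiral HPLC before going on.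

Step 6
Reactants: 8 (2S)-liquiritigenin
Product: 9 (2S)-7,4'-bis(tert-butyldimethylsilyloxy)flavanone
Conditions: MTBSTFA (3 equiv), MeCN, 40 °C
Reagents that add atoms: N-methyl-N-(tert-butyldimethylsilyl)trifluoroacetamide (MTBSTFA), CN(C(=O)C(F)(F)F)[Si](C)(C)C(C)(C)C
Why: Trans-silylation of both phenols by the N-silylamide is a neutral silyl transfer that needs no base, so the flavanone enolate required for retro-oxa-Michael opening and racemisation of C2 is never formed.

Step 7
Reactants: 10 1,3,5-tris(benzyloxy)benzene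
Product: 11 2-bromo-1,3,5-tris(benzyloxy)benzene
Conditions: NBS (1.0 equiv), CH2Cl2, −40 → 0 °C
Reagents that add atoms: N-bromosuccinimide, O=C1CCC(=O)N1Br
Why: Electrophilic aromatic bromination of the phloroglucinol triether, whose three free positions are equivalent, should stop at the monobromide with one equivalent of NBS because bromine deactivates the ring.

Step 8
Reactants: 11 2-bromo-1,3,5-tris(benzyloxy)benzene; 9 (2S)-7,4'-bis(tert-butyldimethylsilyloxy)flavanone
Product: 14 (2S)-4-[2,4,6-tris(benzyloxy)phenyl]-7,4'-bis(tert-butyldimethylsilyloxy)flavan-4-ol (both C4 epimers), via aryllithium 12 (not isolated), via arylcerium dichloride 13 (not isolated)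
Conditions: 11 (1.6 equiv), n-BuLi, THF, −78 °C; anhydrous CeCl3, THF, −78 °C; then 9, −78 → −40 °C; aq. NH4Cl
Reagents that add atoms: none
Why: Bromine–lithium exchange outruns benzylic deprotonation at −78 °C, and transmetalation to the weakly basic, oxophilic organocerium reagent suppresses enolisation of the ketone (and with it E1cB opening of ring C) in favour of 1,2-addition; the new C4 centre forms without useful control, which does not matter because it becomes planar in step 9.

Step 9
Reactants: 14 (2S)-4-[2,4,6-tris(benzyloxy)phenyl]-7,4'-bis(tert-butyldimethylsilyloxy)flavan-4-ol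
Product: 16 (2S,4S)-4-[2,4,6-tris(benzyloxy)phenyl]-7,4'-bis(tert-butyldimethylsilyloxy)flavan (2,4-cis), via flavan-4-yl cation 15 (not isolated)
Conditions: Et3SiH (5 equiv), then CF3CO2H (10 equiv), CH2Cl2, −78 → −20 °C
Reagents that add atoms: none
Why: Ionic hydrogenation, in which CF3CO2H ionises the tertiary benzylic alcohol to a cation stabilised by the para 7-siloxy oxygen and Et3SiH delivers hydride along the axial trajectory on the face opposite to the pseudo-equatorial ring B (chair-like transition state, both aryl groups equatorial in the product), which sets C4 as S, cis to C2.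

Step 10
Reactants: 16 (2S,4S)-4-[2,4,6-tris(benzyloxy)phenyl]-7,4'-bis(tert-butyldimethylsilyloxy)flavan; 17 lauroyl chloride (dodecanoyl chloride)
Product: 18 1-{2,4,6-tris(benzyloxy)-3-[(2S,4S)-7-(tert-butyldimethylsilyloxy)-2-(4-(tert-butyldimethylsilyloxy)phenyl)chroman-4-yl]phenyl}dodecan-1-one
Conditions: 17 (1.2 equiv), SnCl4 (1.2 equiv), CH2Cl2, −78 → −30 °C; cold aq. NaHCO3
Reagents that add atoms: none
Why: Friedel–Crafts acylation goes to ring D because this phloroglucinol triether is far more nucleophilic than ring A (one alkoxy and one less donating siloxy group) or ring B, both free positions of ring D give the same product, and the first acyl group deactivates the ring against a second acylation.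

Step 11
Reactants: 18 the bis-TBS tris-benzyl lauroyl flavan from step 10
Product: 19 1-{2,4,6-tris(benzyloxy)-3-[(2S,4S)-7-hydroxy-2-(4-hydroxyphenyl)chroman-4-yl]phenyl}dodecan-1-one
Conditions: TBAF (2.4 equiv), AcOH (2.4 equiv), THF, 0 °C
Reagents that add atoms: none
Why: Fluoride-induced cleavage of the two aryl silyl ethers is driven by Si–F bond formation, acetic acid keeps the liberated phenoxides protonated, and the benzyl ethers, the ketone and both stereocentres are inert to these conditions.

Step 12
Reactants: 19 the tris-benzyl lauroyl flavan diphenol from step 11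
Product: 20 1-{2,4,6-trihydroxy-3-[(2S,4S)-7-hydroxy-2-(4-hydroxyphenyl)chroman-4-yl]phenyl}dodecan-1-one (target)
Conditions: H2 (1 atm), 10% Pd/C, EtOAc/MeOH, rt
Reagents that add atoms: none
Why: Catalytic hydrogenolysis removes the three benzyl ethers, while the hydrogen-bonded acylphloroglucinol ketone and the benzylic C2–O1 and C4–H bonds of the flavan are not expected to react at one atmosphere and room temperature, so both stereocentres are kept.

## Compound list

1 | 2',4'-dihydroxyacetophenone | CC(=O)c1ccc(O)cc1O | starting material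
2 | 2'-hydroxy-4'-(methoxymethoxy)acetophenone | CC(=O)c1ccc(OCOC)cc1O | intermediate
3 | 4-hydroxybenzaldehyde | O=Cc1ccc(O)cc1 | starting material
4 | 4-(methoxymethoxy)benzaldehyde | COCOc1ccc(C=O)cc1 | intermediate
5 | aldol adduct, 3-hydroxy-1-[2-hydroxy-4-(methoxymethoxy)phenyl]-3-[4-(methoxymethoxy)phenyl]propan-1-one (racemic, not isolated) | COCOc1ccc(C(O)CC(=O)c2ccc(OCOC)cc2O)cc1 | intermediate
6 | (E)-2'-hydroxy-4,4'-bis(methoxymethoxy)chalcone | COCOc1ccc(/C=C/C(=O)c2ccc(OCOC)cc2O)cc1 | intermediate
7 | isoliquiritigenin, (E)-2',4,4'-trihydroxychalcone | O=C(/C=C/c1ccc(O)cc1)c1ccc(O)cc1O | intermediate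
8 | (2S)-liquiritigenin, (2S)-7,4'-dihydroxyflavanone | O=C1C[C@@H](c2ccc(O)cc2)Oc2cc(O)ccc12 | intermediate
9 | (2S)-7,4'-bis(tert-butyldimethylsilyloxy)flavanone | O=C1C[C@@H](c2ccc(O[Si](C)(C)C(C)(C)C)cc2)Oc2cc(O[Si](C)(C)C(C)(C)C)ccc12 | intermediate
10 | 1,3,5-tris(benzyloxy)benzene | c1(OCc2ccccc2)cc(OCc2ccccc2)cc(OCc2ccccc2)c1 | starting material
11 | 2-bromo-1,3,5-tris(benzyloxy)benzene | Brc1c(OCc2ccccc2)cc(OCc2ccccc2)cc1OCc1ccccc1 | intermediate
12 | 2,4,6-tris(benzyloxy)phenyllithium (not isolated) | [Li]c1c(OCc2ccccc2)cc(OCc2ccccc2)cc1OCc1ccccc1 | intermediate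
13 | 2,4,6-tris(benzyloxy)phenylcerium dichloride (not isolated) | Cl[Ce](Cl)c1c(OCc2ccccc2)cc(OCc2ccccc2)cc1OCc1ccccc1 | intermediate
14 | (2S)-4-[2,4,6-tris(benzyloxy)phenyl]-7,4'-bis(tert-butyldimethylsilyloxy)flavan-4-ol, C4 not defined (both epimers) | OC1(c2c(OCc3ccccc3)cc(OCc3ccccc3)cc2OCc2ccccc2)C[C@@H](c2ccc(O[Si](C)(C)C(C)(C)C)cc2)Oc2cc(O[Si](C)(C)C(C)(C)C)ccc21 | intermediate
15 | (2S)-4-[2,4,6-tris(benzyloxy)phenyl]-7,4'-bis(tert-butyldimethylsilyloxy)flavan-4-ylium trifluoroacetate (not isolated) | CC(C)(C)[Si](C)(C)Oc1ccc([C@@H]2C[C+](c3c(OCc4ccccc4)cc(OCc4ccccc4)cc3OCc3ccccc3)c3ccc(O[Si](C)(C)C(C)(C)C)cc3O2)cc1.[O-]C(=O)C(F)(F)F | intermediate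
16 | (2S,4S)-4-[2,4,6-tris(benzyloxy)phenyl]-7,4'-bis(tert-butyldimethylsilyloxy)flavan, 2,4-cis | C(c1ccccc1)Oc1cc(OCc2ccccc2)cc(OCc2ccccc2)c1[C@H]1C[C@@H](c2ccc(O[Si](C)(C)C(C)(C)C)cc2)Oc2cc(O[Si](C)(C)C(C)(C)C)ccc21 | intermediate
17 | lauroyl chloride (dodecanoyl chloride) | CCCCCCCCCCCC(=O)Cl | starting material
18 | 1-{2,4,6-tris(benzyloxy)-3-[(2S,4S)-7-(tert-butyldimethylsilyloxy)-2-(4-(tert-butyldimethylsilyloxy)phenyl)chroman-4-yl]phenyl}dodecan-1-one | CCCCCCCCCCCC(=O)c1c(OCc2ccccc2)cc(OCc2ccccc2)c([C@H]2C[C@@H](c3ccc(O[Si](C)(C)C(C)(C)C)cc3)Oc3cc(O[Si](C)(C)C(C)(C)C)ccc32)c1OCc1ccccc1 | intermediate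
19 | 1-{2,4,6-tris(benzyloxy)-3-[(2S,4S)-7-hydroxy-2-(4-hydroxyphenyl)chroman-4-yl]phenyl}dodecan-1-one | CCCCCCCCCCCC(=O)c1c(OCc2ccccc2)cc(OCc2ccccc2)c([C@H]2C[C@@H](c3ccc(O)cc3)Oc3cc(O)ccc32)c1OCc1ccccc1 | intermediate
20 | 1-{2,4,6-trihydroxy-3-[(2S,4S)-7-hydroxy-2-(4-hydroxyphenyl)chroman-4-yl]phenyl}dodecan-1-one | CCCCCCCCCCCC(=O)c1c(O)cc(O)c([C@H]2C[C@@H](c3ccc(O)cc3)Oc3cc(O)ccc32)c1O | target

## Step count and risks

Total step count: 12. Longest linear sequence: 10 steps (steps 1, 3, 4, 5, 6, 8, 9, 10, 11, 12); steps 2 and 7 are side branches.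

**Step 8.** The di-ortho-substituted aryl nucleophile may act as a base at C3 instead of adding; the enolate would then open ring C by E1cB elimination, with loss of material and of the C2 configuration, or addition may be too slow for steric reasons. The fallback replaces carbonyl addition by cross-coupling and sets out from 9. Ketone 9 is converted without an enolate (Tf2O, 2,6-di-tert-butyl-4-methylpyridine, CH2Cl2, 0 °C) into the (S)-2H-chromen-4-yl triflate F1. Aryllithium 12, made from 11 as in step 8, is transmetalated with ZnCl2 to the arylzinc chloride F2. Negishi coupling of F1 and F2 (Pd(OAc)2, SPhos, THF, 50 °C, zerovalent palladium forming in the flask) should give the 4-aryl-flav-3-ene F3. Under the conditions of step 9, F3 is protonated at C3 to cation 15 and reduced, so the fallback comes back to the route at 16.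

**Step 10.** The Lewis acid, chelated between the new ketone and an ortho benzyloxy group, may cleave benzyl ethers; silyl groups may be lost, ring A may be acylated in competition, or the C4–ring D bond may be cleaved by acid. The fallback replaces electrophilic acylation by a halogen–metal exchange sequence and sets out from 16. Bromination with NBS (1 equiv, CH2Cl2, −40 °C) should give the ring D monobromide F5. Exchange with n-BuLi (THF, −78 °C) gives the aryllithium F6, which is added to dodecanal to give the secondary benzylic alcohol F7 (both carbinol epimers). Oxidation with Dess–Martin periodinane (NaHCO3, CH2Cl2, rt) comes back to the route at 18.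

**Step 9.** Hydride may be delivered to both faces of the cation (poor facial selectivity). The cation may also eliminate to the flav-3-ene, whose C2–O1 bond can ionise in acid and erode the C2 configuration, or acid may cleave the C4–ring D bond. The fallback replaces ionic hydrogenation by catalytic syn-hydrogenation and sets out from 14. Dehydration under non-acidic conditions with methyl N-(triethylammoniumsulfonyl)carbamate (Burgess reagent, toluene, 50 °C, syn-elimination) should give the 4-aryl-flav-3-ene F4, the same compound as F3. Hydrogenation with H2 and [Ir(cod)(PCy3)(py)]PF6 in CH2Cl2 should add both hydrogens to the face of the C3=C4 bond opposite to ring B, which gives the 2,4-cis flavan and comes back to the route at 16.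

## Further compounds

F1 | step 8 | (S)-7-(tert-butyldimethylsilyloxy)-2-[4-(tert-butyldimethylsilyloxy)phenyl]-2H-chromen-4-yl trifluoromethanesulfonate | O=S(=O)(OC1=C[C@@H](c2ccc(O[Si](C)(C)C(C)(C)C)cc2)Oc2cc(O[Si](C)(C)C(C)(C)C)ccc12)C(F)(F)F
F2 | step 8 | 2,4,6-tris(benzyloxy)phenylzinc chloride | Cl[Zn]c1c(OCc2ccccc2)cc(OCc2ccccc2)cc1OCc1ccccc1
F3 | step 8 | (S)-4-[2,4,6-tris(benzyloxy)phenyl]-7-(tert-butyldimethylsilyloxy)-2-[4-(tert-butyldimethylsilyloxy)phenyl]-2H-chromene (4-aryl-flav-3-ene) | c1ccccc1COc1cc(OCc2ccccc2)cc(OCc2ccccc2)c1C1=C[C@@H](c2ccc(O[Si](C)(C)C(C)(C)C)cc2)Oc2cc(O[Si](C)(C)C(C)(C)C)ccc21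
F4 | step 9 | (S)-4-[2,4,6-tris(benzyloxy)phenyl]-7-(tert-butyldimethylsilyloxy)-2-[4-(tert-butyldimethylsilyloxy)phenyl]-2H-chromene (same compound as F3) | c1ccccc1COc1cc(OCc2ccccc2)cc(OCc2ccccc2)c1C1=C[C@@H](c2ccc(O[Si](C)(C)C(C)(C)C)cc2)Oc2cc(O[Si](C)(C)C(C)(C)C)ccc21
F5 | step 10 | (2S,4S)-4-[2,4,6-tris(benzyloxy)-3-bromophenyl]-7,4'-bis(tert-butyldimethylsilyloxy)flavan | Brc1c(OCc2ccccc2)cc(OCc2ccccc2)c([C@H]2C[C@@H](c3ccc(O[Si](C)(C)C(C)(C)C)cc3)Oc3cc(O[Si](C)(C)C(C)(C)C)ccc32)c1OCc1ccccc1
F6 | step 10 | (2S,4S)-4-[2,4,6-tris(benzyloxy)-3-lithiophenyl]-7,4'-bis(tert-butyldimethylsilyloxy)flavan | [Li]c1c(OCc2ccccc2)cc(OCc2ccccc2)c([C@H]2C[C@@H](c3ccc(O[Si](C)(C)C(C)(C)C)cc3)Oc3cc(O[Si](C)(C)C(C)(C)C)ccc32)c1OCc1ccccc1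
F7 | step 10 | 1-{2,4,6-tris(benzyloxy)-3-[(2S,4S)-7-(tert-butyldimethylsilyloxy)-2-(4-(tert-butyldimethylsilyloxy)phenyl)chroman-4-yl]phenyl}dodecan-1-ol (both carbinol epimers) | CCCCCCCCCCCC(O)c1c(OCc2ccccc2)cc(OCc2ccccc2)c([C@H]2C[C@@H](c3ccc(O[Si](C)(C)C(C)(C)C)cc3)Oc3cc(O[Si](C)(C)C(C)(C)C)ccc32)c1OCc1ccccc1
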